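**Assumption:** the spiro quaternary carbon is formed without facial control in the coupling (step 9), and the wanted epimer is taken on after chromatographic separation. Everything before the coupling on the ring side is racemic or achiral by design.

## Retrosynthetic overview

1. The oxetane C–O bond and the secondary C–Br bond are made last, by anti bromo-etherification of the ring C=C by the acetal oxygen of a silyl-locked spiro lactol.
2. The lactol comes from a spiro γ-lactone. The lactone comes from joining a C10 bromodiene ester (as its trienolate) and a C5 chiral vinyl epoxide at the quaternary carbon, with lactonisation in the same step.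
3. The C10 ring ester comes from mesityl oxide and methyl acetoacetate (annulation, reduction/elimination, allylic bromination).
4. The C5 epoxide comes from prenol (Sharpless epoxidation, ene-diol rearrangement, epoxide re-closure).
5. Ring order: carbocycle first, five-membered oxygen ring at the coupling, oxetane last.

## Route

**Step 1**
Reactants: 1 4-methylpent-3-en-2-one (mesityl oxide); 2 methyl 3-oxobutanoate (methyl acetoacetate)
Product: 3 methyl 2,6,6-trimethyl-4-oxocyclohex-2-ene-1-carboxylate (racemic)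
Conditions: ZnCl2 (0.3 equiv), PhMe, reflux, Dean–Stark
Reagents that add atoms: none
Why: A Lewis-acid-mediated Michael addition of the acetoacetate α-carbon to the β,β-dimethyl enone followed by intramolecular aldol condensation (Hagemann/Robinson-type annulation) closes the carbocycle with the gem-dimethyl carbon next to the ester-bearing carbon; the one stereocentre is racemic and is erased in step 3.

**Step 2**
Reactants: 3 methyl 2,6,6-trimethyl-4-oxocyclohex-2-ene-1-carboxylate
Product: 4 methyl 4-hydroxy-2,6,6-trimethylcyclohex-2-ene-1-carboxylate (racemic, cis/trans mixture)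
Conditions: NaBH4, CeCl3·7H2O, MeOH, −20 °C
Reagents that add atoms: none
Why: Luche 1,2-reduction takes the enone carbonyl to the allylic alcohol without touching the ester; the new carbinol centre is uncontrolled and irrelevant because it is eliminated in step 3.

**Step 3**
Reactants: 4 methyl 4-hydroxy-2,6,6-trimethylcyclohex-2-ene-1-carboxylate
Product: 6 methyl 2,6,6-trimethylcyclohexa-1,3-diene-1-carboxylate, via allylic mesylate 5 (not isolated)
Conditions: MsCl, Et3N, CH2Cl2, −20 °C; then DBU, PhMe, 60 °C
Reagents that add atoms: none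
Why: Mesylation followed by DBU-induced vinylogous E1cB (1,4-) elimination through the acidic ester α-hydrogen delivers the fully conjugated dienoate, leaving no stereocentre.

**Step 4**
Reactants: 6 methyl 2,6,6-trimethylcyclohexa-1,3-diene-1-carboxylate
Product: 7 methyl 5-bromo-2,6,6-trimethylcyclohexa-1,3-diene-1-carboxylate (racemic)
Conditions: NBS (1.0 equiv), AIBN (cat.), PhCF3, 80 °C
Reagents that add atoms: N-bromosuccinimide, O=C1CCC(=O)N1Br
Why: Wohl–Ziegler allylic bromination abstracts a hydrogen from the ring CH2 to give an ester-conjugated pentadienyl radical, and bromine is taken up at the terminus remote from the ester so that the conjugated dienoate is kept; the CHBr centre is racemic and becomes sp2 in step 9.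

**Step 5**
Reactants: 8 3-methylbut-2-en-1-ol (prenol)
Product: 9 [(2R)-3,3-dimethyloxiran-2-yl]methanol
Conditions: Ti(OiPr)4 (5 mol %), D-(−)-diethyl tartrate (6 mol %), t-BuOOH, 4 Å MS, CH2Cl2, −20 °C
Reagents that add atoms: tert-butyl hydroperoxide, CC(C)(C)OO
Why: Sharpless asymmetric epoxidation of the allylic alcohol with the D-(−)-tartrate catalyst delivers oxygen to one enantioface and sets the (2R) centre.

**Step 6**
Reactants: 9 [(2R)-3,3-dimethyloxiran-2-yl]methanol
Product: 10 (2S)-3-methylbut-3-ene-1,2-diol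
Conditions: Ti(OiPr)4 (1.5 equiv), CH2Cl2, rt; aq. tartaric acid work-up
Reagents that add atoms: none
Why: In this titanium-alkoxide-mediated epoxy alcohol to ene-diol rearrangement the chelated epoxide opens at the tertiary carbon and loses a methyl proton, so the C2–O bond is untouched and the stereocentre is retained (its descriptor changes to S only through the priority rules).

**Step 7**
Reactants: 10 (2S)-3-methylbut-3-ene-1,2-diol
Product: 11 (2S)-2-hydroxy-3-methylbut-3-en-1-yl 4-methylbenzenesulfonate
Conditions: TsCl (1.05 equiv), Et3N, Bu2SnO (2 mol %), CH2Cl2, 0 °C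
Reagents that add atoms: 4-methylbenzenesulfonyl chloride, Cc1ccc(cc1)S(Cl)(=O)=O
Why: Tin-catalysed sulfonylation is selective for the primary hydroxyl of the 1,2-diol and leaves the stereocentre untouched.

**Step 8**
Reactants: 11 (2S)-2-hydroxy-3-methylbut-3-en-1-yl 4-methylbenzenesulfonate
Product: 12 (2S)-2-(prop-1-en-2-yl)oxirane (volatile; used as a dried Et2O solution)
Conditions: NaH, Et2O, 0 °C → rt
Reagents that add atoms: none
Why: Intramolecular Williamson displacement of the primary tosylate by the secondary alkoxide closes the epoxide with retention at the carbinol carbon.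

**Step 9**
Reactants: 7 methyl 5-bromo-2,6,6-trimethylcyclohexa-1,3-diene-1-carboxylate; 12 (2S)-2-(prop-1-en-2-yl)oxirane
Product: 16 (3R,5R)-9-bromo-6,10,10-trimethyl-3-(prop-1-en-2-yl)-2-oxaspiro[4.5]deca-6,8-dien-1-one, via lithium trienolate 13 (not isolated), via diethylaluminium trienolate 14 (not isolated), via hydroxy ester 15 (not isolated)
Conditions: LDA, THF, −78 → −40 °C; Et2AlCl, −78 °C; 12, −78 → 0 °C; aq. Rochelle salt; then PPTS (cat.), PhH, 50 °C; chromatography
Reagents that add atoms: none
Why: Deprotonation of 7 at C5 gives the linear trienolate, whose aluminium enolate opens the epoxide at its CH2 terminus through the enolate α-carbon (deconjugative α-alkylation by Lewis-acid-assisted enolate–epoxide opening), and the resulting alkoxide lactonises; the carbinol centre comes unchanged from 12, while the quaternary spiro centre forms without facial bias, so 16 is separated by chromatography from its (3R,5S) epimer (about 1:1).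

**Step 10**
Reactants: 16 (3R,5R)-9-bromo-6,10,10-trimethyl-3-(prop-1-en-2-yl)-2-oxaspiro[4.5]deca-6,8-dien-1-one
Product: 17 (3R,5R)-9-bromo-6,10,10-trimethyl-3-(prop-1-en-2-yl)-2-oxaspiro[4.5]deca-6,8-dien-1-ol (anomeric mixture)
Conditions: DIBAL-H (1.2 equiv), CH2Cl2, −78 °C; aq. Rochelle salt
Reagents that add atoms: none
Why: DIBAL-H half-reduction stops at the tetrahedral aluminium hemiacetal at −78 °C and gives the lactol, whose new anomeric centre equilibrates and is fixed in step 11.

**Step 11**
Reactants: 17 (3R,5R)-9-bromo-6,10,10-trimethyl-3-(prop-1-en-2-yl)-2-oxaspiro[4.5]deca-6,8-dien-1-ol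
Product: 18 triethyl{[(1S,3R,5R)-9-bromo-6,10,10-trimethyl-3-(prop-1-en-2-yl)-2-oxaspiro[4.5]deca-6,8-dien-1-yl]oxy}silane
Conditions: TESCl, imidazole, CH2Cl2, 0 °C; chromatography on Et3N-washed silica
Reagents that add atoms: chlorotriethylsilane, CC[Si](Cl)(CC)CC
Why: Silylation of the hemiacetal hydroxyl traps mainly the less hindered (1S) anomer (oxygen on the face of the sp2 ring carbon C6, away from the gem-dimethyl carbon), which is purified from the minor anomer, and it locks the acetal against ring–chain tautomerism so that only the acetal oxygen can reach the ring alkene.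

**Step 12**
Reactants: 18 triethyl{[(1S,3R,5R)-9-bromo-6,10,10-trimethyl-3-(prop-1-en-2-yl)-2-oxaspiro[4.5]deca-6,8-dien-1-yl]oxy}silane
Product: 19 (1S,3R,5S,7S,8S)-8,10-dibromo-7,11,11-trimethyl-3-(prop-1-en-2-yl)-4,6-dioxatricyclo[5.4.0.0^{1,5}]undec-9-ene
Conditions: NBS (1.05 equiv), 4 Å MS, CH2Cl2, dark, −40 → 0 °C
Reagents that add atoms: N-bromosuccinimide, O=C1CCC(=O)N1Br
Why: NBS forms a bromonium ion on the electron-rich trisubstituted C6=C7 bond of 18 on the face opposite to the silyloxy group, and the acetal oxygen opens it at the tertiary carbon in a 4-exo Markovnikov bromoetherification with transfer of the silyl group to succinimide; this anti addition sets the cis-fused oxetane C–O centre and the adjacent C–Br centre trans to it, while the acetal carbon and the two older centres are untouched.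

## Compound list

1 | 4-methylpent-3-en-2-one (mesityl oxide) | CC(=O)C=C(C)C | starting material
2 | methyl 3-oxobutanoate (methyl acetoacetate) | COC(=O)CC(C)=O | starting material
3 | methyl 2,6,6-trimethyl-4-oxocyclohex-2-ene-1-carboxylate (racemic) | COC(=O)C1C(C)=CC(=O)CC1(C)C | intermediate
4 | methyl 4-hydroxy-2,6,6-trimethylcyclohex-2-ene-1-carboxylate (racemic, cis/trans) | COC(=O)C1C(C)=CC(O)CC1(C)C | intermediate
5 | methyl 4-(methanesulfonyloxy)-2,6,6-trimethylcyclohex-2-ene-1-carboxylate (racemic) | COC(=O)C1C(C)=CC(OS(C)(=O)=O)CC1(C)C | intermediate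
6 | methyl 2,6,6-trimethylcyclohexa-1,3-diene-1-carboxylate | COC(=O)C1=C(C)C=CCC1(C)C | intermediate
7 | methyl 5-bromo-2,6,6-trimethylcyclohexa-1,3-diene-1-carboxylate (racemic) | COC(=O)C1=C(C)C=CC(Br)C1(C)C | intermediate
8 | 3-methylbut-2-en-1-ol (prenol) | CC(C)=CCO | starting material
9 | [(2R)-3,3-dimethyloxiran-2-yl]methanol | OC[C@H]1OC1(C)C | intermediate
10 | (2S)-3-methylbut-3-ene-1,2-diol | C=C(C)[C@H](O)CO | intermediate
11 | (2S)-2-hydroxy-3-methylbut-3-en-1-yl 4-methylbenzenesulfonate | C=C(C)[C@H](O)COS(=O)(=O)c1ccc(C)cc1 | intermediate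
12 | (2S)-2-(prop-1-en-2-yl)oxirane | C=C(C)[C@H]1CO1 | intermediate
13 | lithium trienolate of 7 (lithium (5-bromo-2,6,6-trimethylcyclohexa-2,4-dien-1-ylidene)(methoxy)methanolate) | [Li+].COC([O-])=C1C(C)=CC=C(Br)C1(C)C | intermediate
14 | diethylaluminium trienolate (O-diethylalumanyl ketene acetal of 7) | CC[Al](CC)OC(OC)=C1C(C)=CC=C(Br)C1(C)C | intermediate
15 | methyl 5-bromo-1-[(2R)-2-hydroxy-3-methylbut-3-en-1-yl]-2,6,6-trimethylcyclohexa-2,4-diene-1-carboxylate (both C1 epimers) | C=C(C)[C@H](O)CC1(C(=O)OC)C(C)=CC=C(Br)C1(C)C | intermediate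
16 | (3R,5R)-9-bromo-6,10,10-trimethyl-3-(prop-1-en-2-yl)-2-oxaspiro[4.5]deca-6,8-dien-1-one | C=C(C)[C@H]1C[C@@]2(C(=O)O1)C(C)=CC=C(Br)C2(C)C | intermediate
17 | (3R,5R)-9-bromo-6,10,10-trimethyl-3-(prop-1-en-2-yl)-2-oxaspiro[4.5]deca-6,8-dien-1-ol (anomeric mixture) | C=C(C)[C@H]1C[C@@]2(C(O)O1)C(C)=CC=C(Br)C2(C)C | intermediate
18 | triethyl{[(1S,3R,5R)-9-bromo-6,10,10-trimethyl-3-(prop-1-en-2-yl)-2-oxaspiro[4.5]deca-6,8-dien-1-yl]oxy}silane | C=C(C)[C@H]1C[C@@]2([C@@H](O1)O[Si](CC)(CC)CC)C(C)=CC=C(Br)C2(C)C | intermediate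
19 | (1S,3R,5S,7S,8S)-8,10-dibromo-7,11,11-trimethyl-3-(prop-1-en-2-yl)-4,6-dioxatricyclo[5.4.0.0^{1,5}]undec-9-ene | C=C(C)[C@H]1C[C@@]23[C@@H](O1)O[C@]2(C)[C@@H](Br)C=C(Br)C3(C)C | target

## Step count and risks

Total step count: 12 (steps 1–4 ring fragment, steps 5–8 side-chain fragment, steps 9–12 after the union).
Longest linear sequence: 8 steps (1, 2, 3, 4, 9, 10, 11, 12; the branch 5–8 then 9–12 is equally long).

**Most likely to fail, first: step 9.** The trienolate carbon is flanked by two fully substituted carbons, and an aluminium-activated vinyl epoxide can also be attacked at its allylic carbon. The fallback replaces epoxide opening by a Lewis-acid-free SN2 alkylation with a primary triflate. It sets out from 7 (its partner is made from 10) and comes back to the route at 16. Diol 10 is converted in one pot (Tf2O, 2,6-lutidine, CH2Cl2, −78 °C; then TBSOTf) into (2S)-2-[(tert-butyldimethylsilyl)oxy]-3-methylbut-3-en-1-yl trifluoromethanesulfonate F1. The lithium trienolate of 7 (LDA, THF–DMPU, −78 °C) is alkylated at its α-carbon by F1 to give methyl 5-bromo-1-{(2R)-2-[(tert-butyldimethylsilyl)oxy]-3-methylbut-3-en-1-yl}-2,6,6-trimethylcyclohexa-2,4-diene-1-carboxylate F2 as both C1 epimers. TBAF (THF, rt) then removes the silyl group and the alkoxide lactonises to 16, which is separated from its spiro epimer as before. This fallback does not improve the 1:1 outcome at the quaternary centre.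

**Second: step 12.** The 4-exo closure is slow by nature, and Br+ can be diverted to the isopropenyl group. The fallback masks that alkene during the bromination and unveils it last. It sets out from 16 and comes back to the route at 19.
- Oxymercuration–demercuration (Hg(OAc)2, THF–H2O; then NaBH4, NaOH) hydrates the isopropenyl group of 16 to (3R,5R)-9-bromo-3-(2-hydroxypropan-2-yl)-6,10,10-trimethyl-2-oxaspiro[4.5]deca-6,8-dien-1-one F3.
- DIBAL-H (CH2Cl2, −78 °C) gives the lactol (3R,5R)-9-bromo-3-(2-hydroxypropan-2-yl)-6,10,10-trimethyl-2-oxaspiro[4.5]deca-6,8-dien-1-ol F4.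
- TESCl/imidazole silylates only the hemiacetal hydroxyl, giving 2-[(1S,3R,5R)-9-bromo-6,10,10-trimethyl-1-(triethylsilyloxy)-2-oxaspiro[4.5]deca-6,8-dien-3-yl]propan-2-ol F5.
- NBS (CH2Cl2, −40 °C) closes the oxetane to 2-[(1S,3R,5S,7S,8S)-8,10-dibromo-7,11,11-trimethyl-4,6-dioxatricyclo[5.4.0.0^{1,5}]undec-9-en-3-yl]propan-2-ol F6.
- Burgess reagent (PhMe, 50 °C) dehydrates the tertiary alcohol towards the methyl group to give 19.

**Third: step 4.** The radical bromination may give positional isomers or attack the ring methyl group. The fallback places the bromine by enolate chemistry at the ketone stage. It sets out from 3 and comes back to the route at 7.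
- The dianion of 3 (LDA 2.2 equiv, THF, −78 °C) is brominated at the α′-carbon with 1,2-dibromotetrachloroethane to give methyl 5-bromo-2,6,6-trimethyl-4-oxocyclohex-2-ene-1-carboxylate F7.
- Luche reduction (NaBH4, CeCl3, MeOH, −40 °C) gives methyl 5-bromo-4-hydroxy-2,6,6-trimethylcyclohex-2-ene-1-carboxylate F8.
- MsCl/Et3N gives methyl 5-bromo-4-(methanesulfonyloxy)-2,6,6-trimethylcyclohex-2-ene-1-carboxylate F9, and DBU then effects the same 1,4-elimination as in step 3 to give 7.

## Further compounds

F1 | step 9 | (2S)-2-[(tert-butyldimethylsilyl)oxy]-3-methylbut-3-en-1-yl trifluoromethanesulfonate | C=C(C)[C@H](O[Si](C)(C)C(C)(C)C)COS(=O)(=O)C(F)(F)F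
F2 | step 9 | methyl 5-bromo-1-{(2R)-2-[(tert-butyldimethylsilyl)oxy]-3-methylbut-3-en-1-yl}-2,6,6-trimethylcyclohexa-2,4-diene-1-carboxylate | C=C(C)[C@H](O[Si](C)(C)C(C)(C)C)CC1(C(=O)OC)C(C)=CC=C(Br)C1(C)C
F3 | step 12 | (3R,5R)-9-bromo-3-(2-hydroxypropan-2-yl)-6,10,10-trimethyl-2-oxaspiro[4.5]deca-6,8-dien-1-one | CC(C)(O)[C@H]1C[C@@]2(C(=O)O1)C(C)=CC=C(Br)C2(C)C
F4 | step 12 | (3R,5R)-9-bromo-3-(2-hydroxypropan-2-yl)-6,10,10-trimethyl-2-oxaspiro[4.5]deca-6,8-dien-1-ol | CC(C)(O)[C@H]1C[C@@]2(C(O)O1)C(C)=CC=C(Br)C2(C)C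
F5 | step 12 | 2-[(1S,3R,5R)-9-bromo-6,10,10-trimethyl-1-(triethylsilyloxy)-2-oxaspiro[4.5]deca-6,8-dien-3-yl]propan-2-ol | CC(C)(O)[C@H]1C[C@@]2([C@@H](O1)O[Si](CC)(CC)CC)C(C)=CC=C(Br)C2(C)C
F6 | step 12 | 2-[(1S,3R,5S,7S,8S)-8,10-dibromo-7,11,11-trimethyl-4,6-dioxatricyclo[5.4.0.0^{1,5}]undec-9-en-3-yl]propan-2-ol | CC(C)(O)[C@H]1C[C@@]23[C@@H](O1)O[C@]2(C)[C@@H](Br)C=C(Br)C3(C)C
F7 | step 4 | methyl 5-bromo-2,6,6-trimethyl-4-oxocyclohex-2-ene-1-carboxylate | COC(=O)C1C(C)=CC(=O)C(Br)C1(C)C
F8 | step 4 | methyl 5-bromo-4-hydroxy-2,6,6-trimethylcyclohex-2-ene-1-carboxylate | COC(=O)C1C(C)=CC(O)C(Br)C1(C)C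
F9 | step 4 | methyl 5-bromo-4-(methanesulfonyloxy)-2,6,6-trimethylcyclohex-2-ene-1-carboxylate | COC(=O)C1C(C)=CC(OS(C)(=O)=O)C(Br)C1(C)C
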